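At the 25 h reading I look first at the starting material still in the flask, and I want to know beforehand which way of charging leaves least of it.

    starting material + enzyme ⇌ complex A (K1 = 1000 L mol⁻¹, k1 = 370 L mol⁻¹ min⁻¹)
    complex A → enzyme + target (k2 = 4.1 min⁻¹)
    second substrate + enzyme ⇌ complex B (K3 = 120 L mol⁻¹, k3 = 410 L mol⁻¹ min⁻¹)
    complex B → enzyme + second product (k4 = 0.26 min⁻¹)
    target + enzyme ⇌ isomer of the product + enzyme, rate k5*[enzyme]*[target] forward; the back reaction follows from the equilibrium constant (K5 = 1.7, k5 = 13 L mol⁻¹ min⁻¹)
    second substrate ⇌ dormant form (K6 = 0.17, k6 = 0.0013 min⁻¹)
    starting material + target → side product (k7 = 0.027 L mol⁻¹ min⁻¹)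

| setting | summer | autumn | midnight | noon |
|---|---|---|---|---|
| starting material | 0.020 M | 0.020 M (fed, over 20 h) | 0.020 M | 0.020 M |
| second substrate | 0.0400 M (fed, over 20 h) | 0.0400 M | 0.0400 M | 0.0400 M (in portions, 2, over 20 h) |
| enzyme | 20 µM | 20 µM | 20 µM | 20 µM |
| time | 25 h | 25 h | 25 h | 25 h |
| remark | all else is in the flask from the start; the feed brings no volume worth counting | all else is in the flask from the start; the feed brings no volume worth counting | everything together at the start | first portion at the start, last at 20 h |

* the flask that comes out highest in amount of target, in percent of the starting material charged, or "all alike" when all lie within 1.5 percentage points (summer / autumn / midnight / noon / all alike)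
* target at the end, in percent of the starting material charged, summer
* target at the end, in percent of the starting material charged, autumn
* target at the end, in percent of the starting material charged, midnight
* target at the end, in percent of the starting material charged, noon

- percent here means starting material units held: one side product counts as two
- run time (summer): 25 h

- Complex B has a half-life of 2.7 min by step 4 alone in midnight, much shorter than the 1.6 h of starting material by step 1 there, so I treat the complexes as steady. With the enzyme wholly free, steps 1 and 2 would then clear starting material at 0.407 h⁻¹.
- Second substrate parks the enzyme as complex B, its resting state, with half-occupation at 0.00897 M. In autumn the dormant form relaxes with a half-life of 1.29 h, much shorter than the run, so I count 0.0342 M of free second substrate, which leaves a free enzyme fraction of 20.8%.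
- I carry one quantity, the clearing constant: the pseudo-first-order rate of starting material loss, the free-enzyme rate times the free fraction, 0.0846 h⁻¹. I neglect the enzyme held by starting material, the second substrate used up, and the starting material lost by step 7.
- For midnight, plain decay over the run leaves 12.1% of the starting material.
- For autumn, I integrate a steady feed against this loss, then add the decay after the feed, and 31.6% remains.
- For summer, the free fraction falls as second substrate comes in, and integrating it gives 9.28 h of full-enzyme time, which leaves 2.28%.
- For noon, half the second substrate stands until 20 h, which gives 7.92 h and leaves 3.97%.
- So I charge the starting material at the start and feed second substrate as in summer, since by this reckoning that leaves less starting material than the other three. My reckoning stops here and gives no figure for target.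
- The forecast gives 72.8% of target for summer, 54.5% for autumn, 63.3% for midnight and 70.8% for noon, and picks summer, saying “Feeding the second substrate keeps enzyme free early”.
- The flasks end with target at 73.2% in summer, 54.6% in autumn, 63.8% in midnight and 71.6% in noon. Starting material stands at 3.1% in summer, 28.9% in autumn, 10.1% in midnight and 3.62% in noon.
- The neighbour of autumn charged with 8.0 × 10⁻⁶ M of enzyme has its clearing constant scaled with the enzyme to 0.0338 h⁻¹, and the same feed reckoning leaves 61.4% of the starting material. That flask ends with 27.5% of target and 61.0% of starting material.

The constants are those of an exercise, and the outcome is calculated.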